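## Analysis of the target

The target has one ring, a γ-butyrolactone, numbered here O1, C1 (carbonyl), C2, C3, C4. C2 carries an exocyclic E alkylidene (C2=C1') that continues as the chain C1'–C10', C3 carries the acetate, and C4 carries a 2-methylprop-1-enyl group. The two ring stereocentres are adjacent and trans, C3 (S) and C4 (R), which is the erythro C3/C4 pattern of a 2-deoxy-D-pentose. The third stereocentre, the secondary carbinol C3' (R), lies five bonds from the ring and cannot be relayed from it. Four alkenes are defined: E at C2=C1', E at the trisubstituted C4'=C5', Z at the trisubstituted C8'=C9' (a neryl unit), and E in the 4-hydroxycinnamyl group ether-linked to C10'. The sensitive sites are the C3 acetate (allylic, on a Michael-accepting alkylidene lactone, lost under base by γ-deprotonation or SN2' attack), the bis-allylic ether and electron-rich styrene (acid, oxidants), the ionisable allylic carbinol and the free phenol. The difficulty is that alkene geometries must be made, C3' must be set without help from the ring, and three hydroxyls must be told apart so that only the C3 oxygen is acetylated. The plan rests on one feature: C3' is bonded to C4', the methyl-bearing carbon of the E C4'=C5' alkene. That is the pattern left when a methyl alkyne CH3–C≡C–C6' is hydrometalated syn with the metal next to the methyl group and the alkenyl metal adds to a C1'–C3' aldehyde.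

## Retrosynthetic reasoning

**Protecting-group endgame (35 ⇐ 34 ⇐ 33 ⇐ 32).** The phenol and the C3' carbinol of 35 are uncovered last from the bis-TBS ether 34 under buffered acidic fluoride, because the allylic acetate does not tolerate base. The acetate of 34 is placed on the free C3 hydroxyl of 33. That hydroxyl comes from the triethylsilyl ether 32, whose more labile silyl group can be removed by mild acid next to the two TBS ethers. This order is what makes the three oxygens distinguishable.

**C2=C1' alkylidene (32 ⇐ 30 ⇐ 28 + 22).** The exocyclic alkene is cut to the aldol adduct 30, and the C2–C1' bond behind it to the lactone 28 and the aldehyde 22. The cut is convergent and leaves both ring stereocentres in a small building block. The forward reaction needs an enolate of a β-silyloxy lactone that survives long enough to add, and an elimination of the activated C1' oxygen that favours the E alkene.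

**Lactone from the chiral pool (28 ⇐ 27 ⇐ 26 ⇐ 25 ⇐ 24 ⇐ 23).** C3 and C4 of 28 map onto C3 and C4 of 2-deoxy-D-ribose 23 with the right absolute configuration and the right trans relationship. Oxidation of the lactol gives 24. Bis-silylation (25) and selective release of the primary hydroxyl (26) allow oxidation to the aldehyde 27, and a Wittig isopropylidenation gives 28. No asymmetric step is needed for the ring.

**Adjusting C1' (22 ⇐ 21 ⇐ 20 ⇐ 19).** The aldehyde 22 comes from the primary alcohol 21, which comes from the differentially silylated 20 (primary triethylsilyl, secondary TBS), made by silylating the carbinol 19. These are functional-group changes only.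

**Key disconnection C3'–C4' (19 ⇐ 13 + 16).** The bond between the carbinol carbon and the methyl-bearing alkene carbon is cut. The alkenyl half is traced to the methyl alkyne 13 and the carbonyl half to the three-carbon aldehyde 16. One flask must then deliver the C–C bond, the E trisubstituted alkene (from syn addition of a metal hydride) and the C3' configuration (from a chiral ligand on zinc). Cutting C2'–C3' or C5'–C6' instead would separate the making of the alkene from the making of the stereocentre.

**Ether C–O bond (13 ⇐ 7 + 11).** The bis-allylic ether is made last before the key step, from the enynol 7 and the cinnamyl bromide 11. The electron-rich styrene and the aryl silyl ether therefore never meet a peracid, periodic acid, basic methanol or an alkyllithium.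

**Methyl alkyne from the neryl unit (7 ⇐ 5 ⇐ 3 ⇐ 2 ⇐ 1).** The methyl group on the alkyne is put on by C-methylation of the terminal alkyne 5. Compound 5 arises from the aldehyde 3 by Ohira–Bestmann homologation, with loss of the acetate in the same flask. Compound 3 arises by periodate cleavage of the terminal epoxide 2 of neryl acetate 1. The acetate deactivates the proximal alkene toward the peracid and so decides which alkene is cut, and the Z alkene C8'=C9' is bought, not made.

**Small partners (11 ⇐ 10 ⇐ 9 ⇐ 8; 16 ⇐ 15 ⇐ 14).** The bromide 11 comes from methyl 4-hydroxycinnamate 8 by silylation (9), ester reduction (10) and bromination. The aldehyde 16 comes from propane-1,3-diol 14 by mono-silylation (15) and oxidation.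

## Alternatives that were turned down

**Alternative 1:** The lactone is cut at C1–C2 and C1–O1, so that the carbonyl carbon is carbon monoxide A3. In the forward step the (E)-vinyl iodide diol A2 would undergo oxidative addition to Pd(PPh3)4 (zerovalent palladium) and CO insertion, and the acylpalladium would be captured by the C4 hydroxyl to give A1, which is identical with 33.
- For it: the alkene geometry is carried from the vinyl iodide with retention, so no elimination has to be E-selective, and A1 enters the same last two steps as the chosen route. On the C2=C1' geometry this alternative is the stronger one.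
- Against it: A2 needs iodine on C2, trans to C2', next to an anti diol that already bears the isobutenyl group. That calls for a proximal, syn hydrometalation–iodination of a propargylic diol, with its own regiochemical doubt, and for an asymmetric synthesis of the diol.
- The C3' carbinol and the E C4'=C5' alkene would still have to be made by other means, so the alternative solves the ring only.
- Zerovalent palladium would meet an allylic C4–O bond and a bis-allylic ether, both of which can ionise.
- Comparison: the chosen route takes both ring stereocentres from 23 without an asymmetric step and puts its risk into one bond formation that also sets C3'. The price is an elimination whose geometry must be watched.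

**Alternative 2:** The C3–C4 bond is cut together with the lactone C–O bond. The α-chiral, γ-silyloxy, 2-methoxycarbonyl allylboronate A6 would add to 3-methylbut-2-enal A5 through a chair transition state (silyloxy group equatorial, C2' chain axial) to give the ester A4, which lactonises to 32.
- For it: one step sets C3, C4 and the E alkylidene, and no chiral pool is needed. Around the ring this is shorter than five steps from 23 plus aldol and dehydration, and on that count it is the stronger plan.
- Against it: A6 must be made as a single isomer with a boron-bearing stereocentre at C1', a defined silyl enol ether and the whole side chain including C3' already in place.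
- Ester-substituted allylboronates are deactivated and normally need acid catalysis, under which the silyl enol ether is doubtful. A 1,3-boron shift would scramble the reagent.
- C3' must still be set while A6 is being made, so nothing is saved there.
- Comparison: the chosen route uses partners that are each a few reliable steps from commercial materials and keeps the uncertain chemistry in a single, well-understood organozinc addition.

**Alternative 3:** The C2'–C3' bond is cut. The silyl dienolate A9, made from the (E)-α-ethylidene lactone A10, would add through its terminal CH2 to the enal A8 under SiCl4 and a chiral bisphosphoramide to give A7, with C3' and the E alkylidene formed in the coupling.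
- For it: the stereocentre is made in the fragment union itself, and A7 emerges with the carbinol free and the ring oxygen silylated. The three steps that adjust C1' in the chosen route (12–14) are not needed, so on convergence this alternative is stronger.
- Against it: A9 has a silyloxy leaving group on C3 next to the C4 hydrogen. Loss of silanol gives an aromatic 2-silyloxyfuran, both when A10 is enolised and in the chlorosilane medium.
- A10 would itself come from 28 by an aldol–dehydration, so the E/Z question is only moved to an earlier compound.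
- The catalyst system is best established for simpler dienolates and unbranched conjugated aldehydes, whereas A8 is α-branched and exposes a bis-allylic ether and an electron-rich styrene to SiCl4. α- versus γ-attack is a further open point.
- Comparison: the chosen route sets C3' under neutral organozirconium and organozinc conditions that leave the ethers and silyl groups alone, with a trivial aldehyde partner.

Key step: step 11

Assumption: commercial neryl acetate of high Z purity is used as the source of C5'–C10', because the acetate steers the peracid to the distal alkene and is lost in the alkynylation flask.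

## Route

Step 1
Reactants: 1 neryl acetate [(Z)-3,7-dimethylocta-2,6-dien-1-yl acetate]
Product: 2 (Z)-5-(3,3-dimethyloxiran-2-yl)-3-methylpent-2-en-1-yl acetate (racemic at the oxirane carbon)
Conditions: mCPBA (1.05 equiv), NaHCO3, CH2Cl2, 0 °C
Reagents that add atoms: 3-chloroperbenzoic acid, O=C(OO)c1cccc(Cl)c1
Why: Prilezhaev epoxidation; the distal trisubstituted alkene is the more electron-rich because the proximal one is deactivated by the allylic acetate, so one equivalent of peracid should react there, and the new stereocentre is destroyed in step 2.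

Step 2
Reactants: 2 (Z)-5-(3,3-dimethyloxiran-2-yl)-3-methylpent-2-en-1-yl acetate
Product: 3 (Z)-3-methyl-6-oxohex-2-en-1-yl acetate
Conditions: H5IO6 (1.2 equiv), THF/H2O, 0 °C
Reagents that add atoms: none
Why: Epoxide hydration and periodate glycol cleavage in one flask; water opens the protonated epoxide at the tertiary carbon, so the aldehyde oxygen is the former oxirane oxygen and the three-carbon end leaves as a ketone, while the allylic acetate and the Z alkene are untouched at 0 °C.

Step 3
Reactants: 3 (Z)-3-methyl-6-oxohex-2-en-1-yl acetate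
Product: 5 (Z)-3-methylhept-2-en-6-yn-1-ol, via acetoxy alkyne 4 (not isolated)
Conditions: dimethyl (1-diazo-2-oxopropyl)phosphonate (1.3 equiv), K2CO3 (2.5 equiv), MeOH, 0 °C → rt, 16 h
Reagents that add atoms: dimethyl (1-diazo-2-oxopropyl)phosphonate, COP(=O)(OC)C(=[N+]=[N-])C(C)=O
Why: Ohira–Bestmann homologation: methoxide deacetylates the reagent, the diazophosphonate anion adds to the aldehyde, and loss of phosphate and N2 with a 1,2-hydrogen shift gives the terminal alkyne; the same K2CO3/MeOH medium transesterifies the allylic acetate, so the free alcohol is uncovered without a separate step.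

Step 4
Reactants: 5 (Z)-3-methylhept-2-en-6-yn-1-ol
Product: 7 (Z)-3-methyloct-2-en-6-yn-1-ol, via dilithio derivative 6 (not isolated)
Conditions: n-BuLi (2.1 equiv), THF, −78 → −20 °C; MeI (1.05 equiv), −78 °C → rt
Reagents that add atoms: iodomethane, CI
Why: Acetylide alkylation; in THF without polar additives the acetylide carbon is far more nucleophilic toward MeI than the lithium alkoxide, so one equivalent should methylate carbon only, and doing it here keeps strong base away from the later bis-allylic ether, which could undergo Wittig rearrangement.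

Step 5
Reactants: 8 methyl (E)-4-hydroxycinnamate
Product: 9 methyl (E)-3-[4-(tert-butyldimethylsilyloxy)phenyl]prop-2-enoate
Conditions: TBSCl (1.2 equiv), imidazole (2.5 equiv), DMF, rt
Reagents that add atoms: tert-butyldimethylsilyl chloride, CC(C)(C)[Si](C)(C)Cl
Why: Imidazole-promoted silylation of a phenol; the aryl TBS ether survives hydride, neutral bromination and the organometallic steps and is cleaved by fluoride at the end.

Step 6
Reactants: 9 methyl (E)-3-[4-(tert-butyldimethylsilyloxy)phenyl]prop-2-enoate
Product: 10 (E)-3-[4-(tert-butyldimethylsilyloxy)phenyl]prop-2-en-1-ol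
Conditions: i-Bu2AlH (2.3 equiv), CH2Cl2, −78 °C; aq. potassium sodium tartrate
Reagents that add atoms: none
Why: 1,2-Reduction of an α,β-unsaturated ester by an aluminium hydride; two hydrides are delivered to the carbonyl carbon and the E alkene is retained.

Step 7
Reactants: 10 (E)-3-[4-(tert-butyldimethylsilyloxy)phenyl]prop-2-en-1-ol
Product: 11 (E)-1-(3-bromoprop-1-enyl)-4-(tert-butyldimethylsilyloxy)benzene
Conditions: CBr4 (1.2 equiv), PPh3 (1.25 equiv), CH2Cl2, 0 °C, 20 min; short silica pad, used at once
Reagents that add atoms: carbon tetrabromide, BrC(Br)(Br)Br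
Why: Appel bromination under neutral conditions; the primary allylic alkoxyphosphonium is displaced by bromide at the unhindered terminus, and the ionisable product is not stored.

Step 8
Reactants: 7 (Z)-3-methyloct-2-en-6-yn-1-ol; 11 (E)-1-(3-bromoprop-1-enyl)-4-(tert-butyldimethylsilyloxy)benzene
Product: 13 (Z)-3-methyloct-2-en-6-ynyl (E)-3-[4-(tert-butyldimethylsilyloxy)phenyl]prop-2-enyl ether, via sodium alkoxide 12 (not isolated)
Conditions: NaH (1.1 equiv), THF, 0 °C; then 11 (1.15 equiv), n-Bu4NI (5 mol%), 0 °C → rt
Reagents that add atoms: none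
Why: Williamson ether synthesis; the primary allylic alkoxide displaces bromide from a very reactive cinnamyl bromide at its primary carbon, which should be faster than attack of the alkoxide on the aryl silyl ether in THF at 0 °C, and the internal alkyne carries no acidic hydrogen.

Step 9
Reactants: 14 propane-1,3-diol
Product: 15 3-(triethylsilyloxy)propan-1-ol
Conditions: 14 (4 equiv), TESCl (1 equiv), Et3N (1.2 equiv), CH2Cl2, 0 °C
Reagents that add atoms: chlorotriethylsilane, CC[Si](Cl)(CC)CC
Why: Statistical mono-silylation; a large excess of the cheap diol suppresses bis-silylation and is removed by aqueous washing.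

Step 10
Reactants: 15 3-(triethylsilyloxy)propan-1-ol
Product: 16 3-(triethylsilyloxy)propanal
Conditions: Dess–Martin periodinane (1.2 equiv), NaHCO3, CH2Cl2, 0 °C → rt; used fresh
Reagents that add atoms: none
Why: Dess–Martin oxidation under buffered, non-basic conditions, which avoids both cleavage of the primary triethylsilyl ether and β-elimination of the silyloxy group.

Step 11
Reactants: 13 (Z)-3-methyloct-2-en-6-ynyl (E)-3-[4-(tert-butyldimethylsilyloxy)phenyl]prop-2-enyl ether; 16 3-(triethylsilyloxy)propanal
Product: 19 (3R,4E,8Z)-10-{(E)-3-[4-(tert-butyldimethylsilyloxy)phenyl]prop-2-enyloxy}-4,8-dimethyl-1-(triethylsilyloxy)deca-4,8-dien-3-ol, via alkenylzirconocene chloride 17 (not isolated), via alkenyl(methyl)zinc 18 (not isolated)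
Conditions: Cp2Zr(H)Cl (1.3 equiv), CH2Cl2, rt; solvent exchange to toluene; Me2Zn (1.3 equiv), −65 → −30 °C; (−)-MIB [(2S)-3-exo-morpholinoisoborneol, 15 mol%], then 16 (1.5 equiv, slow addition), −30 → 0 °C; aq. NH4Cl
Reagents that add atoms: none
Why: Cp2Zr(H)Cl adds Zr–H syn across the alkyne of 13, and with a small excess the two regioisomeric alkenylzirconium species interconvert by a second addition and β-hydride elimination, so zirconium settles on the less hindered, methyl-bearing carbon (17). Me2Zn then takes over the alkenyl group with retention of geometry (18), and the zinc amino-alkoxide formed from the ligand and Me2Zn binds both 18 and the aldehyde, the sp2 alkenyl group migrating in preference to methyl through the dinuclear six-membered array typical of amino-alcohol-catalysed organozinc additions. The closest known reaction type is the one-flask alkyne hydrozirconation, zirconium-to-zinc transmetalation and ligand-controlled alkenylzinc addition to aldehydes, for which an internal methyl alkyne is a less common substrate. No ring is closed, and one C–C bond (C3'–C4') is formed. The new stereocentre C3' is controlled by the ligand alone: (−)-MIB, the antipode that directs organozinc groups to the Si face of aldehydes, should give the (R)-carbinol because the alkenyl group outranks the CH2CH2OSi arm, and the antipodal ligand is equally accessible should the facial sense prove reversed. The E geometry of C4'=C5' follows from syn addition and stereoretentive transmetalation. Chemoselectivity rests on the much faster reaction of Zr–H with an alkyne than with trisubstituted or styrenyl alkenes, and on the inertness of the silyl ethers and the bis-allylic ether to these neutral organometallics. Enantioselectivity requires the ligand-accelerated path to outrun the achiral addition promoted by Cp2Zr(CH3)Cl, which is why the solvent is changed to toluene, the temperature is kept low and the aldehyde is added slowly.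

Step 12
Reactants: 19 (3R,4E,8Z)-10-{(E)-3-[4-(tert-butyldimethylsilyloxy)phenyl]prop-2-enyloxy}-4,8-dimethyl-1-(triethylsilyloxy)deca-4,8-dien-3-ol
Product: 20 (3R,4E,8Z)-3-(tert-butyldimethylsilyloxy)-10-{(E)-3-[4-(tert-butyldimethylsilyloxy)phenyl]prop-2-enyloxy}-4,8-dimethyl-1-(triethylsilyloxy)deca-4,8-diene
Conditions: TBSCl (1.5 equiv), imidazole (3 equiv), DMF, rt
Reagents that add atoms: tert-butyldimethylsilyl chloride, CC(C)(C)[Si](C)(C)Cl
Why: Imidazole-promoted silylation of the secondary allylic alcohol under non-acidic conditions that leave the primary triethylsilyl ether and the cinnamyl ether untouched; C3' is not involved in bond breaking.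

Step 13
Reactants: 20 (3R,4E,8Z)-3-(tert-butyldimethylsilyloxy)-10-{(E)-3-[4-(tert-butyldimethylsilyloxy)phenyl]prop-2-enyloxy}-4,8-dimethyl-1-(triethylsilyloxy)deca-4,8-diene
Product: 21 (3R,4E,8Z)-3-(tert-butyldimethylsilyloxy)-10-{(E)-3-[4-(tert-butyldimethylsilyloxy)phenyl]prop-2-enyloxy}-4,8-dimethyldeca-4,8-dien-1-ol
Conditions: PPTS (0.15 equiv), MeOH/CH2Cl2 (1:1), 0 °C
Reagents that add atoms: none
Why: Acid-catalysed methanolysis of a primary triethylsilyl ether, which is far faster than that of a secondary alkyl TBS ether or an aryl TBS ether, both of which resist mild protic acid.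

Step 14
Reactants: 21 (3R,4E,8Z)-3-(tert-butyldimethylsilyloxy)-10-{(E)-3-[4-(tert-butyldimethylsilyloxy)phenyl]prop-2-enyloxy}-4,8-dimethyldeca-4,8-dien-1-ol
Product: 22 (3R,4E,8Z)-3-(tert-butyldimethylsilyloxy)-10-{(E)-3-[4-(tert-butyldimethylsilyloxy)phenyl]prop-2-enyloxy}-4,8-dimethyldeca-4,8-dienal
Conditions: Dess–Martin periodinane (1.3 equiv), NaHCO3, CH2Cl2, 0 °C → rt
Reagents that add atoms: none
Why: Dess–Martin oxidation; the buffered, non-basic medium should prevent β-elimination of the C3' silyloxy group from the β-silyloxy aldehyde and does not touch the alkenes.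

Step 15
Reactants: 23 2-deoxy-D-ribose
Product: 24 2-deoxy-D-ribono-1,4-lactone [(4S,5R)-4-hydroxy-5-(hydroxymethyl)dihydrofuran-2(3H)-one]
Conditions: Br2 (1.5 equiv), BaCO3, H2O, rt, dark
Reagents that add atoms: none
Why: Bromine-water oxidation of the cyclic hemiacetal of an aldose to the aldonolactone, which settles as the five-membered lactone; only the anomeric C–H is oxidised, so C3 and C4 keep their configuration.

Step 16
Reactants: 24 2-deoxy-D-ribono-1,4-lactone
Product: 25 (4S,5R)-4-(triethylsilyloxy)-5-[(triethylsilyloxy)methyl]dihydrofuran-2(3H)-one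
Conditions: TESCl (2.4 equiv), imidazole (4 equiv), DMF, 0 °C → rt
Reagents that add atoms: chlorotriethylsilane, CC[Si](Cl)(CC)CC
Why: Exhaustive imidazole-promoted silylation; triethylsilyl is chosen for the ring oxygen because it must later be removed selectively next to two TBS ethers.

Step 17
Reactants: 25 (4S,5R)-4-(triethylsilyloxy)-5-[(triethylsilyloxy)methyl]dihydrofuran-2(3H)-one
Product: 26 (4S,5R)-5-(hydroxymethyl)-4-(triethylsilyloxy)dihydrofuran-2(3H)-one
Conditions: HF·pyridine, pyridine, THF, 0 °C; NaHCO3 quench
Reagents that add atoms: none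
Why: Buffered HF·pyridine cleaves the unhindered primary triethylsilyl ether faster than the secondary one, a standard selective desilylation; the lactone is stable to these conditions.

Step 18
Reactants: 26 (4S,5R)-5-(hydroxymethyl)-4-(triethylsilyloxy)dihydrofuran-2(3H)-one
Product: 27 (2S,3S)-5-oxo-3-(triethylsilyloxy)tetrahydrofuran-2-carbaldehyde
Conditions: Dess–Martin periodinane (1.3 equiv), NaHCO3, CH2Cl2, 0 °C → rt; crude, used at once
Reagents that add atoms: none
Why: Dess–Martin oxidation under buffered conditions, chosen because the α-alkoxy, β-silyloxy aldehyde would epimerise or eliminate under amine bases (the descriptor changes only because CHO outranks the ring carbon).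

Step 19
Reactants: 27 (2S,3S)-5-oxo-3-(triethylsilyloxy)tetrahydrofuran-2-carbaldehyde
Product: 28 (4S,5R)-5-(2-methylprop-1-enyl)-4-(triethylsilyloxy)dihydrofuran-2(3H)-one
Conditions: i-PrPPh3I (1.3 equiv), n-BuLi (1.25 equiv), THF, 0 °C; then 27, −78 → 0 °C
Reagents that add atoms: isopropyltriphenylphosphonium iodide, CC(C)[P+](c1ccccc1)(c1ccccc1)c1ccccc1.[I-]
Why: Wittig olefination with a non-stabilised ylide; addition to the aldehyde at −78 °C should be much faster than attack on the lactone or α-deprotonation, so C4 keeps its configuration and no alkene geometry arises because the new terminus carries two methyl groups.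

Step 20
Reactants: 28 (4S,5R)-5-(2-methylprop-1-enyl)-4-(triethylsilyloxy)dihydrofuran-2(3H)-one; 22 (3R,4E,8Z)-3-(tert-butyldimethylsilyloxy)-10-{(E)-3-[4-(tert-butyldimethylsilyloxy)phenyl]prop-2-enyloxy}-4,8-dimethyldeca-4,8-dienal
Product: 30 (4S,5R)-3-[(3R,4E,8Z)-3-(tert-butyldimethylsilyloxy)-10-{(E)-3-[4-(tert-butyldimethylsilyloxy)phenyl]prop-2-enyloxy}-1-hydroxy-4,8-dimethyldeca-4,8-dienyl]-5-(2-methylprop-1-enyl)-4-(triethylsilyloxy)dihydrofuran-2(3H)-one (epimers at ring C3 and side-chain C1), via lithium enolate 29 (not isolated)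
Conditions: 28 (1.3 equiv), LiN(i-Pr)2 (1.35 equiv), THF, −78 °C, 30 min; 22, −78 °C; AcOH, −78 °C
Reagents that add atoms: none
Why: Lithium enolate aldol addition; enolates of 3-silyloxy-γ-lactones can be formed and trapped at −78 °C before silanolate is expelled, and the two new stereocentres need no control because both are removed in step 21.

Step 21
Reactants: 30 aldol adduct of 28 and 22 (epimer mixture)
Product: 32 (3E,4S,5R)-3-[(3R,4E,8Z)-3-(tert-butyldimethylsilyloxy)-10-{(E)-3-[4-(tert-butyldimethylsilyloxy)phenyl]prop-2-enyloxy}-4,8-dimethyldeca-4,8-dienylidene]-5-(2-methylprop-1-enyl)-4-(triethylsilyloxy)dihydrofuran-2(3H)-one, via methanesulfonate 31 (not isolated)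
Conditions: MsCl (1.5 equiv), Et3N (3 equiv), CH2Cl2, 0 °C; then DBU (3 equiv), 0 °C → rt
Reagents that add atoms: none
Why: Mesylation followed by E1cB elimination; of the two β-leaving groups of the C2 enolate, methanesulfonate is far better than silanolate, so the exocyclic alkene forms, and the E isomer is expected to predominate because the chain is kept away from the enolate oxygen in the transition state and from the carbonyl oxygen in the product; any Z isomer is removed by chromatography.

Step 22
Reactants: 32 (3E,4S,5R)-3-[(3R,4E,8Z)-3-(tert-butyldimethylsilyloxy)-10-{(E)-3-[4-(tert-butyldimethylsilyloxy)phenyl]prop-2-enyloxy}-4,8-dimethyldeca-4,8-dienylidene]-5-(2-methylprop-1-enyl)-4-(triethylsilyloxy)dihydrofuran-2(3H)-one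
Product: 33 (3E,4S,5R)-3-[(3R,4E,8Z)-3-(tert-butyldimethylsilyloxy)-10-{(E)-3-[4-(tert-butyldimethylsilyloxy)phenyl]prop-2-enyloxy}-4,8-dimethyldeca-4,8-dienylidene]-4-hydroxy-5-(2-methylprop-1-enyl)dihydrofuran-2(3H)-one
Conditions: PPTS (0.2 equiv), MeOH/CH2Cl2 (1:1), 0 °C → rt
Reagents that add atoms: none
Why: Acid-catalysed methanolysis of the triethylsilyl ether, which is much more acid-labile than the secondary alkyl TBS ether, while the aryl TBS ether is stable to mild protic acid (fluoride is avoided here for that reason).

Step 23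
Reactants: 33 (3E,4S,5R)-3-[(3R,4E,8Z)-3-(tert-butyldimethylsilyloxy)-10-{(E)-3-[4-(tert-butyldimethylsilyloxy)phenyl]prop-2-enyloxy}-4,8-dimethyldeca-4,8-dienylidene]-4-hydroxy-5-(2-methylprop-1-enyl)dihydrofuran-2(3H)-one
Product: 34 (2R,3S,4E)-4-[(3R,4E,8Z)-3-(tert-butyldimethylsilyloxy)-10-{(E)-3-[4-(tert-butyldimethylsilyloxy)phenyl]prop-2-enyloxy}-4,8-dimethyldeca-4,8-dienylidene]-2-(2-methylprop-1-enyl)-5-oxooxolan-3-yl acetate
Conditions: Ac2O (3 equiv), pyridine, DMAP (0.1 equiv), CH2Cl2, 0 °C
Reagents that add atoms: acetic anhydride, CC(=O)OC(C)=O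
Why: DMAP-catalysed acylation of the only free hydroxyl, with retention at C3; pyridine at 0 °C is too weak a base to remove the γ-hydrogen that would expel the new allylic acetate.

Step 24
Reactants: 34 (2R,3S,4E)-4-[(3R,4E,8Z)-3-(tert-butyldimethylsilyloxy)-10-{(E)-3-[4-(tert-butyldimethylsilyloxy)phenyl]prop-2-enyloxy}-4,8-dimethyldeca-4,8-dienylidene]-2-(2-methylprop-1-enyl)-5-oxooxolan-3-yl acetate
Product: 35 (2R,3S,4E)-4-[(3R,4E,8Z)-3-hydroxy-10-{(E)-3-(4-hydroxyphenyl)prop-2-enyloxy}-4,8-dimethyldeca-4,8-dienylidene]-2-(2-methylprop-1-enyl)-5-oxooxolan-3-yl acetate (CNP0237370.1)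
Conditions: HF·pyridine (excess), pyridine, THF, 0 °C → rt
Reagents that add atoms: none
Why: Fluoride-driven cleavage of both Si–O bonds under pyridine-buffered, weakly acidic conditions, under which the allylic acetate is neither eliminated nor transferred and the allylic carbinol and cinnamyl ether should not ionise.

## Compound list

1 | neryl acetate, (Z)-3,7-dimethylocta-2,6-dien-1-yl acetate | CC(C)=CCC/C(C)=C\COC(C)=O | starting material
2 | (Z)-5-(3,3-dimethyloxiran-2-yl)-3-methylpent-2-en-1-yl acetate (racemic epoxide) | CC1(C)OC1CC/C(C)=C\COC(C)=O | intermediate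
3 | (Z)-3-methyl-6-oxohex-2-en-1-yl acetate | O=CCC/C(C)=C\COC(C)=O | intermediate
4 | (Z)-3-methylhept-2-en-6-yn-1-yl acetate (not isolated) | C#CCC/C(C)=C\COC(C)=O | intermediate
5 | (Z)-3-methylhept-2-en-6-yn-1-ol | C#CCC/C(C)=C\CO | intermediate
6 | dilithio derivative of 5, lithium alkoxide and lithium acetylide (not isolated) | [Li]C#CCC/C(C)=C\CO[Li] | intermediate
7 | (Z)-3-methyloct-2-en-6-yn-1-ol | CC#CCC/C(C)=C\CO | intermediate
8 | methyl (E)-4-hydroxycinnamate | COC(=O)/C=C/c1ccc(O)cc1 | starting material
9 | methyl (E)-3-[4-(tert-butyldimethylsilyloxy)phenyl]prop-2-enoate | COC(=O)/C=C/c1ccc(O[Si](C)(C)C(C)(C)C)cc1 | intermediate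
10 | (E)-3-[4-(tert-butyldimethylsilyloxy)phenyl]prop-2-en-1-ol | OC/C=C/c1ccc(O[Si](C)(C)C(C)(C)C)cc1 | intermediate
11 | (E)-1-(3-bromoprop-1-enyl)-4-(tert-butyldimethylsilyloxy)benzene | BrC/C=C/c1ccc(O[Si](C)(C)C(C)(C)C)cc1 | intermediate
12 | sodium (Z)-3-methyloct-2-en-6-yn-1-olate (not isolated) | CC#CCC/C(C)=C\C[O-].[Na+] | intermediate
13 | (Z)-3-methyloct-2-en-6-ynyl (E)-3-[4-(tert-butyldimethylsilyloxy)phenyl]prop-2-enyl ether | CC#CCC/C(C)=C\COC/C=C/c1ccc(O[Si](C)(C)C(C)(C)C)cc1 | intermediate
14 | propane-1,3-diol | OCCCO | starting material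
15 | 3-(triethylsilyloxy)propan-1-ol | CC[Si](CC)(CC)OCCCO | intermediate
16 | 3-(triethylsilyloxy)propanal | O=CCCO[Si](CC)(CC)CC | intermediate
17 | [(2E,6Z)-8-{(E)-3-[4-(tert-butyldimethylsilyloxy)phenyl]prop-2-enyloxy}-6-methylocta-2,6-dien-2-yl]chlorobis(cyclopentadienyl)zirconium (not isolated) | C/C(=C\CC/C(C)=C\COC/C=C/c1ccc(O[Si](C)(C)C(C)(C)C)cc1)[Zr](Cl)(C1C=CC=C1)C1C=CC=C1 | intermediate
18 | [(2E,6Z)-8-{(E)-3-[4-(tert-butyldimethylsilyloxy)phenyl]prop-2-enyloxy}-6-methylocta-2,6-dien-2-yl](methyl)zinc (not isolated) | C/C(=C\CC/C(C)=C\COC/C=C/c1ccc(O[Si](C)(C)C(C)(C)C)cc1)[Zn]C | intermediate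
19 | (3R,4E,8Z)-10-{(E)-3-[4-(tert-butyldimethylsilyloxy)phenyl]prop-2-enyloxy}-4,8-dimethyl-1-(triethylsilyloxy)deca-4,8-dien-3-ol | CC[Si](CC)(CC)OCC[C@@H](O)/C(C)=C/CC/C(C)=C\COC/C=C/c1ccc(O[Si](C)(C)C(C)(C)C)cc1 | intermediate
20 | (3R,4E,8Z)-3-(tert-butyldimethylsilyloxy)-10-{(E)-3-[4-(tert-butyldimethylsilyloxy)phenyl]prop-2-enyloxy}-4,8-dimethyl-1-(triethylsilyloxy)deca-4,8-diene | CC[Si](CC)(CC)OCC[C@@H](O[Si](C)(C)C(C)(C)C)/C(C)=C/CC/C(C)=C\COC/C=C/c1ccc(O[Si](C)(C)C(C)(C)C)cc1 | intermediate
21 | (3R,4E,8Z)-3-(tert-butyldimethylsilyloxy)-10-{(E)-3-[4-(tert-butyldimethylsilyloxy)phenyl]prop-2-enyloxy}-4,8-dimethyldeca-4,8-dien-1-ol | OCC[C@@H](O[Si](C)(C)C(C)(C)C)/C(C)=C/CC/C(C)=C\COC/C=C/c1ccc(O[Si](C)(C)C(C)(C)C)cc1 | intermediate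
22 | (3R,4E,8Z)-3-(tert-butyldimethylsilyloxy)-10-{(E)-3-[4-(tert-butyldimethylsilyloxy)phenyl]prop-2-enyloxy}-4,8-dimethyldeca-4,8-dienal | O=CC[C@@H](O[Si](C)(C)C(C)(C)C)/C(C)=C/CC/C(C)=C\COC/C=C/c1ccc(O[Si](C)(C)C(C)(C)C)cc1 | intermediate
23 | 2-deoxy-D-ribose | O=CC[C@H](O)[C@H](O)CO | starting material
24 | 2-deoxy-D-ribono-1,4-lactone, (4S,5R)-4-hydroxy-5-(hydroxymethyl)dihydrofuran-2(3H)-one | O=C1C[C@H](O)[C@@H](CO)O1 | intermediate
25 | (4S,5R)-4-(triethylsilyloxy)-5-[(triethylsilyloxy)methyl]dihydrofuran-2(3H)-one | O=C1C[C@H](O[Si](CC)(CC)CC)[C@@H](CO[Si](CC)(CC)CC)O1 | intermediate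
26 | (4S,5R)-5-(hydroxymethyl)-4-(triethylsilyloxy)dihydrofuran-2(3H)-one | O=C1C[C@H](O[Si](CC)(CC)CC)[C@@H](CO)O1 | intermediate
27 | (2S,3S)-5-oxo-3-(triethylsilyloxy)tetrahydrofuran-2-carbaldehyde | O=C1C[C@H](O[Si](CC)(CC)CC)[C@@H](C=O)O1 | intermediate
28 | (4S,5R)-5-(2-methylprop-1-enyl)-4-(triethylsilyloxy)dihydrofuran-2(3H)-one | O=C1C[C@H](O[Si](CC)(CC)CC)[C@@H](C=C(C)C)O1 | intermediate
29 | lithium enolate of 28, lithium (4S,5R)-5-(2-methylprop-1-enyl)-4-(triethylsilyloxy)-4,5-dihydrofuran-2-olate (not isolated) | [Li]OC1=C[C@H](O[Si](CC)(CC)CC)[C@@H](C=C(C)C)O1 | intermediate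
30 | (4S,5R)-3-[(3R,4E,8Z)-3-(tert-butyldimethylsilyloxy)-10-{(E)-3-[4-(tert-butyldimethylsilyloxy)phenyl]prop-2-enyloxy}-1-hydroxy-4,8-dimethyldeca-4,8-dienyl]-5-(2-methylprop-1-enyl)-4-(triethylsilyloxy)dihydrofuran-2(3H)-one, epimers at ring C3 and side-chain C1 | O=C1O[C@H](C=C(C)C)[C@@H](O[Si](CC)(CC)CC)C1C(O)C[C@@H](O[Si](C)(C)C(C)(C)C)/C(C)=C/CC/C(C)=C\COC/C=C/c1ccc(O[Si](C)(C)C(C)(C)C)cc1 | intermediate
31 | methanesulfonate of 30 at the side-chain C1 hydroxyl (not isolated) | O=C1O[C@H](C=C(C)C)[C@@H](O[Si](CC)(CC)CC)C1C(OS(C)(=O)=O)C[C@@H](O[Si](C)(C)C(C)(C)C)/C(C)=C/CC/C(C)=C\COC/C=C/c1ccc(O[Si](C)(C)C(C)(C)C)cc1 | intermediate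
32 | (3E,4S,5R)-3-[(3R,4E,8Z)-3-(tert-butyldimethylsilyloxy)-10-{(E)-3-[4-(tert-butyldimethylsilyloxy)phenyl]prop-2-enyloxy}-4,8-dimethyldeca-4,8-dienylidene]-5-(2-methylprop-1-enyl)-4-(triethylsilyloxy)dihydrofuran-2(3H)-one | CC[Si](CC)(CC)O[C@H]1/C(=C\C[C@@H](O[Si](C)(C)C(C)(C)C)/C(C)=C/CC/C(C)=C\COC/C=C/c2ccc(O[Si](C)(C)C(C)(C)C)cc2)C(=O)O[C@@H]1C=C(C)C | intermediate
33 | (3E,4S,5R)-3-[(3R,4E,8Z)-3-(tert-butyldimethylsilyloxy)-10-{(E)-3-[4-(tert-butyldimethylsilyloxy)phenyl]prop-2-enyloxy}-4,8-dimethyldeca-4,8-dienylidene]-4-hydroxy-5-(2-methylprop-1-enyl)dihydrofuran-2(3H)-one | O[C@H]1/C(=C\C[C@@H](O[Si](C)(C)C(C)(C)C)/C(C)=C/CC/C(C)=C\COC/C=C/c2ccc(O[Si](C)(C)C(C)(C)C)cc2)C(=O)O[C@@H]1C=C(C)C | intermediate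
34 | (2R,3S,4E)-4-[(3R,4E,8Z)-3-(tert-butyldimethylsilyloxy)-10-{(E)-3-[4-(tert-butyldimethylsilyloxy)phenyl]prop-2-enyloxy}-4,8-dimethyldeca-4,8-dienylidene]-2-(2-methylprop-1-enyl)-5-oxooxolan-3-yl acetate | CC(=O)O[C@H]1/C(=C\C[C@@H](O[Si](C)(C)C(C)(C)C)/C(C)=C/CC/C(C)=C\COC/C=C/c2ccc(O[Si](C)(C)C(C)(C)C)cc2)C(=O)O[C@@H]1C=C(C)C | intermediate
35 | (2R,3S,4E)-4-[(3R,4E,8Z)-3-hydroxy-10-{(E)-3-(4-hydroxyphenyl)prop-2-enyloxy}-4,8-dimethyldeca-4,8-dienylidene]-2-(2-methylprop-1-enyl)-5-oxooxolan-3-yl acetate | CC(=O)O[C@H]1/C(=C\C[C@@H](O)/C(C)=C/CC/C(C)=C\COC/C=C/c2ccc(O)cc2)C(=O)O[C@@H]1C=C(C)C | target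

## Step count and least certain steps

Total: 24 steps. Longest linear sequence: 14 steps (steps 1–4, 8, 11–14, 20–24, starting from 1).

**Step 11 (key step).** Three things can go wrong.
- Positional selection in the hydrozirconation may be incomplete, because a methyl group and a CH2R group differ little in size, so some zirconium may remain on C5'.
- Enantioselectivity may be eroded, because the unbranched aliphatic aldehyde can also react through the achiral zirconocene-promoted path.
- The aldehyde may lose silanolate by β-elimination.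

The fallback sets the stereocentre by reduction instead of addition. Starting from 13 and 16, the same hydrozirconation and zinc transmetalation is run without ligand (CH2Cl2, 0 °C) to give the racemic carbinol rac-19 F1. Dess–Martin oxidation gives the enone (4E,8Z)-10-{(E)-3-[4-(tert-butyldimethylsilyloxy)phenyl]prop-2-enyloxy}-4,8-dimethyl-1-(triethylsilyloxy)deca-4,8-dien-3-one F2, at which stage the regioisomeric enone can be removed by chromatography. Corey–Bakshi–Shibata reduction with (S)-2-methyl-CBS-oxazaborolidine and catecholborane in toluene at −78 °C, with the 1-methylalkenyl group acting as the large substituent, returns to the route at 19.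

**Step 21.** The elimination may give poor E/Z selectivity, since the in-plane C2' substituent meets the C3 silyloxy group in the E isomer. Prolonged exposure to DBU may also cause γ-deprotonation with loss of the C3' silyloxy group. The fallback replaces elimination by a Horner–Wadsworth–Emmons olefination and sets out from 28. Treatment with LiN(i-Pr)2 (2.2 equiv) and diethyl chlorophosphate in THF at −78 °C (enol phosphate, then 1,3-phosphoryl shift) gives diethyl [(4R,5R)-5-(2-methylprop-1-enyl)-2-oxo-4-(triethylsilyloxy)tetrahydrofuran-3-yl]phosphonate F3. Condensation of F3 with 22 under LiCl and DBU in MeCN at 0 °C, which favours the E alkylidene, returns to the route at 32 and bypasses 30.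

**Step 20.** The lithium enolate 29 may expel triethylsilanolate to give a butenolide before it adds, or it may enolise the β-silyloxy aldehyde. The fallback avoids a free lithium enolate and sets out from 28. LiN(i-Pr)2 is added to 28 and Me3SiCl in THF at −78 °C (in-situ quench) to give the silyl ketene acetal (4S,5R)-5-(2-methylprop-1-enyl)-4-(triethylsilyloxy)-2-(trimethylsilyloxy)-4,5-dihydrofuran F4. A Mukaiyama aldol addition of F4 to 22 with BF3·OEt2 in CH2Cl2 at −78 °C returns to the route at 30.

**Step 19.** The basic ylide may epimerise the α-alkoxy aldehyde, induce β-elimination of silanolate or attack the lactone. The fallback builds the alkene without a basic reagent and sets out from 27. Methylenation with Zn, CH2Br2 and TiCl4 (THF/CH2Cl2, 0 °C) gives (4S,5R)-5-ethenyl-4-(triethylsilyloxy)dihydrofuran-2(3H)-one F5. Cross-metathesis of F5 with 2-methylbut-2-ene (as co-solvent, second-generation Grubbs catalyst, CH2Cl2, 40 °C) returns to the route at 28.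

**Step 8.** The electron-rich bromide 11 may ionise or oligomerise, and the alkoxide 12 may take the silyl group from the aryl silyl ether. The fallback forms the ether by palladium-catalysed allylic substitution and sets out from 10. Acetylation (Ac2O, pyridine) gives (E)-3-[4-(tert-butyldimethylsilyloxy)phenyl]prop-2-enyl acetate F6. Alcohol 7 is converted into its zinc alkoxide with Et2Zn (0.5 equiv) and coupled with F6 using Pd(OAc)2 and 2-(di-tert-butylphosphino)biphenyl (reduced in the flask to zerovalent palladium) in THF at rt. Attack at the unsubstituted terminus of the allylpalladium intermediate returns to the route at 13.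

## Further compounds

F1 | step 11 | rac-19, (4E,8Z)-10-{(E)-3-[4-(tert-butyldimethylsilyloxy)phenyl]prop-2-enyloxy}-4,8-dimethyl-1-(triethylsilyloxy)deca-4,8-dien-3-ol (racemic) | CC[Si](CC)(CC)OCCC(O)/C(C)=C/CC/C(C)=C\COC/C=C/c1ccc(O[Si](C)(C)C(C)(C)C)cc1
F2 | step 11 | (4E,8Z)-10-{(E)-3-[4-(tert-butyldimethylsilyloxy)phenyl]prop-2-enyloxy}-4,8-dimethyl-1-(triethylsilyloxy)deca-4,8-dien-3-one | CC[Si](CC)(CC)OCCC(=O)/C(C)=C/CC/C(C)=C\COC/C=C/c1ccc(O[Si](C)(C)C(C)(C)C)cc1
F3 | step 21 | diethyl [(4R,5R)-5-(2-methylprop-1-enyl)-2-oxo-4-(triethylsilyloxy)tetrahydrofuran-3-yl]phosphonate (epimers at C3) | CCOP(=O)(OCC)C1C(=O)O[C@H](C=C(C)C)[C@H]1O[Si](CC)(CC)CC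
F4 | step 20 | (4S,5R)-5-(2-methylprop-1-enyl)-4-(triethylsilyloxy)-2-(trimethylsilyloxy)-4,5-dihydrofuran | C[Si](C)(C)OC1=C[C@H](O[Si](CC)(CC)CC)[C@@H](C=C(C)C)O1
F5 | step 19 | (4S,5R)-5-ethenyl-4-(triethylsilyloxy)dihydrofuran-2(3H)-one | O=C1C[C@H](O[Si](CC)(CC)CC)[C@@H](C=C)O1
F6 | step 8 | (E)-3-[4-(tert-butyldimethylsilyloxy)phenyl]prop-2-enyl acetate | CC(=O)OC/C=C/c1ccc(O[Si](C)(C)C(C)(C)C)cc1
A1 | alternative 1 | trans β-hydroxy α-(E)-alkylidene γ-lactone bis-silyl ether (identical with 33) | O[C@H]1/C(=C\C[C@@H](O[Si](C)(C)C(C)(C)C)/C(C)=C/CC/C(C)=C\COC/C=C/c2ccc(O[Si](C)(C)C(C)(C)C)cc2)C(=O)O[C@@H]1C=C(C)C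
A2 | alternative 1 | (E)-vinyl iodide with free C3 and C4 hydroxyls | O[C@@H](/C(I)=C\C[C@@H](O[Si](C)(C)C(C)(C)C)/C(C)=C/CC/C(C)=C\COC/C=C/c1ccc(O[Si](C)(C)C(C)(C)C)cc1)[C@H](O)C=C(C)C
A3 | alternative 1 | carbon monoxide | [C-]#[O+]
A4 | alternative 2 | anti γ-hydroxy β-triethylsilyloxy α-(E)-alkylidene methyl ester | COC(=O)/C(=C/C[C@@H](O[Si](C)(C)C(C)(C)C)/C(C)=C/CC/C(C)=C\COC/C=C/c1ccc(O[Si](C)(C)C(C)(C)C)cc1)[C@H](O[Si](CC)(CC)CC)[C@H](O)C=C(C)C
A5 | alternative 2 | 3-methylbut-2-enal | CC(C)=CC=O
A6 | alternative 2 | α-chiral γ-triethylsilyloxy 2-methoxycarbonyl allylboronic acid pinacol ester carrying the side chain | COC(=O)/C(=C\O[Si](CC)(CC)CC)[C@@H](B1OC(C)(C)C(C)(C)O1)C[C@@H](O[Si](C)(C)C(C)(C)C)/C(C)=C/CC/C(C)=C\COC/C=C/c1ccc(O[Si](C)(C)C(C)(C)C)cc1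
A7 | alternative 3 | full skeleton with free C3' carbinol, C3 triethylsilyl ether and aryl TBS ether | CC[Si](CC)(CC)O[C@H]1/C(=C\C[C@@H](O)/C(C)=C/CC/C(C)=C\COC/C=C/c2ccc(O[Si](C)(C)C(C)(C)C)cc2)C(=O)O[C@@H]1C=C(C)C
A8 | alternative 3 | (2E,6Z)-8-{(E)-3-[4-(tert-butyldimethylsilyloxy)phenyl]prop-2-enyloxy}-2,6-dimethylocta-2,6-dienal | O=C/C(C)=C/CC/C(C)=C\COC/C=C/c1ccc(O[Si](C)(C)C(C)(C)C)cc1
A9 | alternative 3 | silyl dienolate, (4S,5R)-2-(tert-butyldimethylsilyloxy)-3-ethenyl-5-(2-methylprop-1-enyl)-4-(triethylsilyloxy)-4,5-dihydrofuran | CC[Si](CC)(CC)O[C@H]1C(C=C)=C(O[Si](C)(C)C(C)(C)C)O[C@@H]1C=C(C)C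
A10 | alternative 3 | (3E,4S,5R)-3-ethylidene-5-(2-methylprop-1-enyl)-4-(triethylsilyloxy)dihydrofuran-2(3H)-one | CC[Si](CC)(CC)O[C@H]1/C(=C\C)C(=O)O[C@@H]1C=C(C)C
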